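In a one-step world, each turnover of the catalyst leaves one target in the flask, and a count of turnovers is a count of target. This flask has a further step after the count, and two colleagues dispute what that step is worth.

| flask | starting material | reagent | free catalyst | time |
|---|---|---|---|---|
| blue | 0.050 M | 1.50 equiv | 11 mol% | 25 min |
| teal | 0.050 M | 2.50 equiv | 11 mol% | 25 min |
| grey | 0.050 M | 3.00 equiv | 11 mol% | 25 min |
| ochre | 0.050 M | 5.00 equiv | 11 mol% | 25 min |
| red | 0.050 M | 8.00 equiv | 11 mol% | 25 min |

    starting material + free catalyst ⇌ catalyst intermediate A (K1 = 58.8 M⁻¹, k1 = 6.94 M⁻¹ min⁻¹)
    reagent + catalyst intermediate A ⇌ catalyst intermediate B (K2 = 8.22 M⁻¹, k2 = 16.2 M⁻¹ min⁻¹)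
    catalyst intermediate B ⇌ catalyst intermediate C (K3 = 0.10, k3 = 16.2 min⁻¹)
    catalyst intermediate C → free catalyst + target (k4 = 0.876 min⁻¹)
    reagent + target → over-reaction product (k5 = 0.485 M⁻¹ min⁻¹)

1. [target] at the end for blue, teal, grey, ochre, red, in this order
2. the shape of the row from first to last (falls, then rises / rises, then falls / rises all the way / falls all the way / hardly changes)

- "hardly changes" means that all values lie within two and a half points (for a concentration: within two and a half percent of the largest)
- run time (blue): 25 min

Both colleagues begin alike. In blue, catalyst intermediates B and C exchange with a half-life of 0.233 s, far shorter than the 0.79 min half-life of intermediate C in the release step. They weigh the catalyst forms by their equilibrium constants at the charged concentrations. That puts 3.05% of the catalyst in blue as intermediate C, which gives 0.669 turnovers in the run. In red the share is 6.63%, which gives 1.45 turnovers.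

The first colleague stops there. Turnovers are target, so the row climbs from 0.00368 M in blue to 0.00799 M in red.

The second colleague objects that target does not stay. Reagent is in excess, so target is lost in a pseudo-first-order step. In blue its half-life by over-reaction alone, with reagent as charged, is 19 min, shorter than the run of 25 min. Let x be the rate constant of over-reaction times the charged reagent times the run time. This is the number of target lifetimes in the run. The survival share is the fraction of target, made at a steady rate, still present at the end: one minus exp(−x), over x. Blue has x = 0.909 and a share of 0.657. Red has x = 4.85 and a share of 0.205.

I side with the second colleague and multiply catalyst charge, turnovers and survival share. That gives 0.00242 M for blue, 0.00258 M for teal, 0.00254 M for grey, 0.00216 M for ochre and 0.00163 M for red. Teal stands highest. I ignored the start-up of the cycle, so I expect these values to run somewhat high.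

The forecast gives lower numbers than mine, 0.0018 M, 0.002 M, 0.002 M, 0.0017 M and 0.0014 M, with the shape "rises, then falls", and it says “Over-reaction scales directly with reagent”.

The simulation gives 0.00195 M, 0.00210 M, 0.00208 M, 0.00178 M and 0.00134 M, so the shape is "rises, then falls", turning at 2.5 equiv. The second colleague wins. The first keeps the direction of the row, though not its size, on the stretch up to 2.5 equiv, where the row rises. My row stands above the simulated one by a factor of 1.24 in blue and 1.22 in red.

The survival share of 0.657 for blue compares with a reading of 0.693, taken as target over target plus over-reaction product, and the 0.205 for red compares with a reading of 0.229. In blue, the release step ran with intermediate C at 2.60% of the catalyst after 12.5 min and 2.54% after 25.0 min, and at the end 93.0% of the reagent's own charge remained beside over-reaction product at 1.73% of the starting material charged. In red, intermediate C stood at 5.31% of the catalyst after 25.0 min, with 96.6% of the reagent's own charge remaining, and in percent of the starting material charged the target at 2.69% lay beside over-reaction product at 9.04%.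

The rate constants belong to no real substance; the flask was simulated.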